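The runs stem from a simulated flask with made-up constants, and the scatter is random.

No rate constant is given, so read one number off the runs instead. Eta's dose is 1.33, where the dose is the Q charged times the time, divided by the same product for blue at its last reading. Epsilon's dose is 0.640.

| flask | Z | Q | remark | time |
|---|---|---|---|---|
| blue | 10 mM | 0.75 mM | run made earlier |  |
| green | 10 mM | 1.2 mM | run made earlier |  |
| violet | 4.8 mM | 0.50 mM | run made earlier |  |
| eta | 10 mM | 0.50 mM |  | 20 min |
| epsilon | 3.0 mM | 0.80 mM |  | 6.0 min |

| blue: time / min | blue: D / % | green: time / min | green: D / % | violet: time / min | violet: D / % |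
|---|---|---|---|---|---|
| 2.00 | 13.2 | 0.833 | 9.6 | 0.833 | 6.0 |
| 4.00 | 21.7 | 1.50 | 13.8 | 2.50 | 11.6 |
| 6.00 | 22.7 | 3.00 | 19.7 | 5.00 | 17.3 |
| 8.00 | 23.8 | 5.00 | 22.8 | 8.00 | 24.8 |
| 10.0 | 25.3 | 10.0 | 31.3 | 10.0 | 24.3 |

(readings scatter by 1 percentage point)

- the numbers in the tables scatter by 1 percentage point (one standard deviation)

- the winner by amount of D, in percent of the Z charged; "neither" if no more than 2 percentage points parts them (eta / epsilon / neither)
- how much D is there at the end, in percent of the Z charged: eta
- how much D is there at the end, in percent of the Z charged: epsilon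

Test the dose first. Blue at 8.00 min and green at 5.00 min have equal doses and read 23.8% and 22.8%, a gap of about one scatter.

Reckon eta in two ways.

Way one, between the last readings of blue and green:
D = 28.6%

Way two, from violet's last reading, which has eta's Q, walking on at green's late gain per dose:
D = 31.4%

They part. Distrust way two, since it stretches a difference of two readings and adds a third, each scattering by 1 percentage point. I commit to way one, with way two as my upper edge.

Reckon epsilon between blue at 6.00 min and violet's last reading:
D = 23.7%

So my eta leads by 5 points, more than the margin.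

The forecast picks eta: eta 29% (27% to 31%), epsilon 23% (21.5% to 24.5%). Its ground: “All three runs then fall on one curve”.

The flask gives eta 30.1% and epsilon 24.0%, so the winner is eta.

    2 Q ⇌ G, settled at all times (K = 1200 M⁻¹)
    Z + Q ⇌ D + Q, rate k2*[Z]*[Q] forward; the back reaction follows from the equilibrium constant (K = 1.40, k = 9.50 M⁻¹ s⁻¹)
    Z + Q ⇌ E + Q, rate k3*[Z]*[Q] forward; the back reaction follows from the equilibrium constant (K = 2.10, k = 200 M⁻¹ s⁻¹)

Carry the dose to a neighbour flask, eta with Q cut to 0.20 mM. Its dose is 0.533, and interpolating between blue's readings at 4.00 min and 6.00 min gives 22.4% at that dose. The neighbour gives 25.9%, more than that. Now count free Q, outside the off-cycle form G. The neighbour keeps 73.8% of its Q free, and eta at 10.0 min keeps 58.7%. The free doses are 0.393 and 0.391. D stands at 25.9% in the neighbour and 25.8% in eta at that time.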